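**Assumption:** the target has no stereocentre, and its ring A–ring C axis (ortho groups OH, OH, OMe, H) is taken as freely rotating at room temperature, so the compound is made as the single achiral species and no stereocontrol is needed.

## Retrosynthetic overview

- The biaryl bond to ring C is cut last: Suzuki–Miyaura coupling of 6-bromoapigenin with the bought ring C boronic acid. It is kept for the end because the ring C ester would itself direct metalation in the hydroxylation.
- Key disconnection: the C5–O bond. 6-Bromoapigenin comes from 6-bromo-7,4'-dihydroxyflavone by carbonyl-directed peri C–H hydroxylation (the proposed new step).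
- The pyranone O1–C2 bond (and C2–C3) is cut next: the bromoflavone comes from 5-bromo-2,4-dihydroxyacetophenone and 4-hydroxybenzaldehyde.
- Ring A then has only one hydroxyl ortho to the ketone when the pyranone closes, so the 6-/8-substitution ambiguity of phloroglucinol-type cyclisations cannot arise; the second oxygen is added afterwards.
- Ring order: rings A, B and C are bought as benzene rings; the pyranone is the only ring formed (step 1).

## Route

**Step 1**
Reactants: 1 1-(5-bromo-2,4-dihydroxyphenyl)ethan-1-one; 2 4-hydroxybenzaldehyde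
Product: 5 bromoflavone [6-bromo-7-hydroxy-2-(4-hydroxyphenyl)-4H-chromen-4-one], via bromochalcone 3 (not isolated), via bromoflavanone 4 (not isolated)
Conditions: pyrrolidine (0.5 equiv), I2 (10 mol %), DMSO, 130 °C
Reagents that add atoms: none
Why: Pyrrolidine-mediated Claisen–Schmidt (aldol) condensation gives chalcone 3, whose only ortho-hydroxyl closes the O1–C2 bond by 6-endo oxa-Michael addition to racemic flavanone 4, and I2-catalysed dehydrogenation with DMSO as terminal oxidant gives the flavone and erases the C2 stereocentre; with a single hydroxyl ortho to the ketone the bromine can only end up at C6.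

**Step 2**
Reactants: 5 bromoflavone [6-bromo-7-hydroxy-2-(4-hydroxyphenyl)-4H-chromen-4-one]
Product: 8 6-bromoapigenin [6-bromo-5,7-dihydroxy-2-(4-hydroxyphenyl)-4H-chromen-4-one], via bis(trifluoroacetate) 6 (not isolated), via tris(trifluoroacetate) 7 (not isolated)
Conditions: [RuCl2(p-cymene)]2 (5 mol %), K2S2O8 (2 equiv), TFA/TFAA (3:1), 80 °C; then H2O/THF, rt
Reagents that add atoms: trifluoroacetic acid, OC(=O)C(F)(F)F (its carboxylate oxygen becomes the C5 oxygen)
Why: Proposed new method: TFAA first caps both phenols as electron-poor trifluoroacetates (6) so that persulfate cannot oxidise them; the pyranone carbonyl then binds cationic divalent ruthenium trifluoroacetate, carboxylate-assisted concerted metalation–deprotonation at the only peri C–H (C5, acidified by the ortho bromine and the meta acyloxy group) gives a five-membered ruthenacycle, K2S2O8 oxidises it to tetravalent ruthenium, C–O reductive elimination gives the C5 trifluoroacetate 7, and water cleaves all three trifluoroacetates to 8, whose new hydroxyl is held by a hydrogen bond to C4=O; the closest known reactions are the ruthenium-catalysed carbonyl-directed C5 hydroxylation of simple protected flavones and chromones and the ortho-hydroxylation of aryl ketones in TFA/TFAA, neither shown for a C–H flanked by bromine on a free polyphenol masked in the flask.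

**Step 3**
Reactants: 8 6-bromoapigenin [6-bromo-5,7-dihydroxy-2-(4-hydroxyphenyl)-4H-chromen-4-one]; 9 [2-methoxy-5-(methoxycarbonyl)phenyl]boronic acid
Product: 10 methyl 3-[5,7-dihydroxy-2-(4-hydroxyphenyl)-4-oxo-4H-chromen-6-yl]-4-methoxybenzoate
Conditions: Pd(OAc)2 (5 mol %), SPhos (10 mol %), K3PO4 (5 equiv), 9 (2 equiv), 1,4-dioxane/H2O (5:1), 80 °C
Reagents that add atoms: none
Why: Suzuki–Miyaura coupling in which SPhos-ligated zerovalent palladium inserts into the hindered, electron-rich C6–Br bond and couples the ortho-methoxy boronic acid; the electron-rich 4-methoxybenzoate ester should survive phosphate at 80 °C, and the new axis carries only small ortho groups, so no stereogenic element is created.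

## Compound list

1 | 1-(5-bromo-2,4-dihydroxyphenyl)ethan-1-one (5-bromo-2,4-dihydroxyacetophenone) | CC(=O)c1cc(Br)c(O)cc1O | starting material
2 | 4-hydroxybenzaldehyde | O=Cc1ccc(O)cc1 | starting material
3 | bromochalcone, (E)-1-(5-bromo-2,4-dihydroxyphenyl)-3-(4-hydroxyphenyl)prop-2-en-1-one, formed in the flask | O=C(/C=C/c1ccc(O)cc1)c1cc(Br)c(O)cc1O | intermediate
4 | bromoflavanone, racemic 6-bromo-7-hydroxy-2-(4-hydroxyphenyl)chroman-4-one, formed in the flask | O=C1CC(c2ccc(O)cc2)Oc2cc(O)c(Br)cc21 | intermediate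
5 | bromoflavone, 6-bromo-7-hydroxy-2-(4-hydroxyphenyl)-4H-chromen-4-one | O=c1cc(-c2ccc(O)cc2)oc2cc(O)c(Br)cc12 | intermediate
6 | bis(trifluoroacetate), 6-bromo-4-oxo-2-[4-(trifluoroacetoxy)phenyl]-4H-chromen-7-yl trifluoroacetate, formed in the flask | O=c1cc(-c2ccc(OC(=O)C(F)(F)F)cc2)oc2cc(OC(=O)C(F)(F)F)c(Br)cc12 | intermediate
7 | tris(trifluoroacetate), 6-bromo-4-oxo-2-[4-(trifluoroacetoxy)phenyl]-4H-chromene-5,7-diyl bis(trifluoroacetate), formed in the flask | O=c1cc(-c2ccc(OC(=O)C(F)(F)F)cc2)oc2cc(OC(=O)C(F)(F)F)c(Br)c(OC(=O)C(F)(F)F)c12 | intermediate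
8 | 6-bromoapigenin, 6-bromo-5,7-dihydroxy-2-(4-hydroxyphenyl)-4H-chromen-4-one | O=c1cc(-c2ccc(O)cc2)oc2cc(O)c(Br)c(O)c12 | intermediate
9 | [2-methoxy-5-(methoxycarbonyl)phenyl]boronic acid | COC(=O)c1ccc(OC)c(B(O)O)c1 | starting material
10 | methyl 3-[5,7-dihydroxy-2-(4-hydroxyphenyl)-4-oxo-4H-chromen-6-yl]-4-methoxybenzoate | COC(=O)c1ccc(OC)c(-c2c(O)cc3oc(-c4ccc(O)cc4)cc(=O)c3c2O)c1 | target

## Step count and risks

Total step count: 3. Longest linear sequence: 3 steps (1 → 5 → 8 → 10).

**Most likely to fail, first: step 2 (the proposed new step).** The C5–H bond lies between the carbonyl and a bromine, which loads the metalation sterically, and the in-flask masking of the phenols is untested. The fallback uses known chemistry only and avoids the C–H hydroxylation altogether; it sets out from boronic acid 9 and comes back to the route at target 10. Bought apigenin F3 is benzylated at O7 and O4' (BnBr, K2CO3, DMF; the chelated 5-OH stays free) to 7-(benzyloxy)-2-[4-(benzyloxy)phenyl]-5-hydroxy-4H-chromen-4-one F4. This is iodinated ortho to the free 5-OH (BnNMe3ICl2, CaCO3, CH2Cl2/MeOH, rt) to the 6-iodide 7-(benzyloxy)-2-[4-(benzyloxy)phenyl]-5-hydroxy-6-iodo-4H-chromen-4-one F5. Suzuki–Miyaura coupling of F5 with 9 (Pd(OAc)2, SPhos, K3PO4, dioxane/H2O, 80 °C) gives methyl 3-{7-(benzyloxy)-2-[4-(benzyloxy)phenyl]-5-hydroxy-4-oxo-4H-chromen-6-yl}-4-methoxybenzoate F6, and hydrogenolysis (H2, Pd/C, EtOAc/MeOH) gives 10.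

**Second: step 3.** The bromide is flanked by two phenoxides under the basic conditions, so oxidative addition may be slow; protodebromination to apigenin and partial ester hydrolysis are the likely side reactions. The fallback couples a protected substrate; it sets out from 8 and comes back at 10. Compound 8 is protected at O7 and O4' (MOMCl, iPr2NEt, CH2Cl2, 0 °C) to 6-bromo-5-hydroxy-7-(methoxymethoxy)-2-[4-(methoxymethoxy)phenyl]-4H-chromen-4-one F7. Coupling with 9 (Pd(OAc)2, SPhos, K3PO4, toluene/H2O, 100 °C) gives methyl 3-{5-hydroxy-7-(methoxymethoxy)-2-[4-(methoxymethoxy)phenyl]-4-oxo-4H-chromen-6-yl}-4-methoxybenzoate F8, and HCl in MeOH at 50 °C removes both acetals to give 10 without touching the methyl ester.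

**Third: step 1.** Both partners are free phenols and react sluggishly in the aldol stage, and the domino may stall at 3 or 4. The fallback replaces aldol/oxidation by acylation/cyclodehydration; it sets out from 1 and comes back at 5. The polyanion of 1 (LiN(SiMe3)2, 4 equiv, THF, −78 °C) is C-acylated with 4-methoxybenzoyl chloride to 1-(5-bromo-2,4-dihydroxyphenyl)-3-(4-methoxyphenyl)propane-1,3-dione F1. Cyclodehydration (H2SO4 cat., AcOH, 95 °C) gives 6-bromo-7-hydroxy-2-(4-methoxyphenyl)-4H-chromen-4-one F2, and BBr3 (CH2Cl2, 0 °C to rt) cleaves the only methyl ether present at this stage to give 5.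

## Further compounds

F1 | step 1 | 1-(5-bromo-2,4-dihydroxyphenyl)-3-(4-methoxyphenyl)propane-1,3-dione | COc1ccc(C(=O)CC(=O)c2cc(Br)c(O)cc2O)cc1
F2 | step 1 | 6-bromo-7-hydroxy-2-(4-methoxyphenyl)-4H-chromen-4-one | COc1ccc(-c2cc(=O)c3cc(Br)c(O)cc3o2)cc1
F3 | step 2 | apigenin, 5,7-dihydroxy-2-(4-hydroxyphenyl)-4H-chromen-4-one (bought, not made) | O=c1cc(-c2ccc(O)cc2)oc2cc(O)cc(O)c12
F4 | step 2 | 7-(benzyloxy)-2-[4-(benzyloxy)phenyl]-5-hydroxy-4H-chromen-4-one | O=c1cc(-c2ccc(OCc3ccccc3)cc2)oc2cc(OCc3ccccc3)cc(O)c12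
F5 | step 2 | 7-(benzyloxy)-2-[4-(benzyloxy)phenyl]-5-hydroxy-6-iodo-4H-chromen-4-one | O=c1cc(-c2ccc(OCc3ccccc3)cc2)oc2cc(OCc3ccccc3)c(I)c(O)c12
F6 | step 2 | methyl 3-{7-(benzyloxy)-2-[4-(benzyloxy)phenyl]-5-hydroxy-4-oxo-4H-chromen-6-yl}-4-methoxybenzoate | COC(=O)c1ccc(OC)c(-c2c(OCc3ccccc3)cc3oc(-c4ccc(OCc5ccccc5)cc4)cc(=O)c3c2O)c1
F7 | step 3 | 6-bromo-5-hydroxy-7-(methoxymethoxy)-2-[4-(methoxymethoxy)phenyl]-4H-chromen-4-one | COCOc1ccc(-c2cc(=O)c3c(O)c(Br)c(OCOC)cc3o2)cc1
F8 | step 3 | methyl 3-{5-hydroxy-7-(methoxymethoxy)-2-[4-(methoxymethoxy)phenyl]-4-oxo-4H-chromen-6-yl}-4-methoxybenzoate | COCOc1ccc(-c2cc(=O)c3c(O)c(-c4cc(C(=O)OC)ccc4OC)c(OCOC)cc3o2)cc1
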